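Readings and results come from a simulation for substances that don't exist.

common to all: catalyst 0.18 mM

|  | left-handed substrate | right-handed substrate | solid reagent | remark | time |
|---|---|---|---|---|---|
| gamma | 0.30 M | 0.30 M | 0.18 M | the very flask that is asked about, followed so far |  |
| beta | 0.15 M | 0.15 M | 0.18 M | run made earlier |  |
| flask | 0.30 M | 0.30 M | 0.180 M |  | 12 min |

| run | time / min | right-handed substrate / % | left-handed substrate / % | left-handed product / % |
|---|---|---|---|---|
| gamma | 1.33 | 49.3 | 49.2 | 0.9 |
| gamma | 2.50 | 47.4 | 46.6 | 2.6 |
| gamma | 4.00 | 48.2 | 44.5 | 6.7 |
| gamma | 5.00 | 47.0 | 45.8 | 5.7 |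
| gamma | 6.00 | 46.7 | 44.6 | 5.2 |
| beta | 1.00 | 50.3 | 50.0 | 2.2 |
| beta | 3.00 | 47.5 | 45.6 | 3.0 |
| beta | 6.00 | 47.0 | 42.3 | 7.4 |
| beta | 8.00 | 44.3 | 40.9 | 8.3 |
| beta | 12.0 | 42.5 | 37.1 | 12.1 |

(each reading ± 1 percentage point)

- catalyst is single-handed; left-handed substrate and right-handed substrate are mirror images of each other, charged as a racemate, each of them at the stated concentration
- given per volume of solution although it is solid: solid reagent
- at the start none of the solid reagent is in solution

- whether the excess of right-handed substrate over left-handed substrate among what is left of the two reaches 90% by 12 min (no / yes)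
- the highest excess of right-handed substrate over left-handed substrate among what is left of the two up to 12 min

In the beta run the left-handed substrate falls further than the right-handed, to 37.1% against 42.5% by 12.0 min, from equal shares. Take two amounts, the log-loss of each hand, meaning the natural logarithm of its charge over what is left: 0.298 and 0.163. If each hand is first order in itself and both share one catalyst and one reagent, whatever slows the run slows both alike and cancels in the ratio, 1.84, the selectivity factor. Gamma, the flask itself, reads 1.67 by 6.00 min with twice the substrate of beta.

With that factor, an excess of 90% asks for 98.4% of the charge to react, more than the 30.0% that the solid reagent covers one-to-one. Run gamma's left-hand loss on steadily to 12 min and 0.796 of that charge remains, so the factor leaves 0.883 of the right-handed charge. My reckoning is an excess of 5.20%.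

The forecast says no and 5%, a little below mine: “The excess of right-handed substrate stays small”.

The flask gives no and 4.67%.

    coupling partner + catalyst + left-handed substrate → catalyst + left-handed product (k = 19.4 /M²/s)
    coupling partner + catalyst + right-handed substrate → catalyst + right-handed product (k = 11.1 /M²/s)
    solid reagent ⇌ coupling partner, rate k3*(cs3 - [coupling partner]) while solid is left; crystals form when [coupling partner] > cs3 (solubility = 0.250 M, k = 0.0150 /s)
    catalyst ⇌ dormant form (K = 0.860, k = 0.00113 /s)
    coupling partner → decomposed reagent (k = 6.78 × 10⁻⁵ /s)

At 0.494 min the flask uses coupling partner on the left-handed substrate 1.7 times as fast as on the right-handed. The dormant form stands at 38.3% by 12.0 min. By then 80% of the left-handed charge remains in the flask, from which the selectivity factor gives 88.6% of the right-handed against the 88% that stands there. In a neighbouring flask with 7.2 × 10⁻⁴ M of catalyst, 66% of the left-handed charge remains by 12.0 min, the factor gives 79.8% of the right-handed against a simulated 79%, and the excess reaches 8.86%.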